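**Retrosynthetic overview**
- The last operation makes the methyl ester C16–OMe bond by methanolysis of an enol lactone (a 3-alkylidene-2(3H)-furanone). This also releases the C15 ketone; acetonide hydrolysis follows in the same flask.
- The enol lactone is the prototropic isomer (H moved from C15 to C11) of a bis-butenolide in which C15 of one labdane butenolide is bonded to C12′ of the other.
- The C15–C12′ bond comes from a vinylogous addition–elimination between a dienyl butenolide (γ-nucleophile) and a 14-O-acetyl alkylidene lactone (electrophile). Attack anti to the 14′-acetate sets C12′.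
- Ring order: no ring is built. Both decalins, both butenolides and all ring stereocentres are bought with two andrographolides; one butenolide is opened in the last step.

Assumption: andrographolide and 14-deoxy-11,12-didehydroandrographolide (bulk plant labdanes) count as cheap commercial starting materials; labdane numbering is used, unprimed for the keto-ester half and primed for the half that keeps its butenolide.

**Step 1**
Reactants: 1 andrographolide
Product: 2 andrographolide 3,19-acetonide
Conditions: 2,2-dimethoxypropane, PPTS (cat.), toluene/DMSO, 80 °C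
Reagents that add atoms: 2,2-dimethoxypropane, COC(C)(C)OC
Why: acid-catalysed transketalisation closes the six-membered 1,3-dioxane on the 1,3-related C3 and C19 hydroxyls only, leaving the allylic 14-OH free; no stereocentre is touched.

**Step 2**
Reactants: 2 andrographolide 3,19-acetonide
Product: 3 andrographolide 3,19-acetonide 14-acetate
Conditions: Ac2O, pyridine, DMAP (cat.), CH2Cl2, 0 °C
Reagents that add atoms: acetic anhydride, CC(=O)OC(C)=O
Why: DMAP-catalysed O-acylation of the only free hydroxyl turns C14–O into a leaving group with retention at C14 (14S); the low temperature suppresses 1,4-elimination of acetic acid.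

**Step 3**
Reactants: 4 14-deoxy-11,12-didehydroandrographolide
Product: 5 14-deoxy-11,12-didehydroandrographolide 3,19-acetonide
Conditions: 2,2-dimethoxypropane, PPTS (cat.), toluene/DMSO, 80 °C
Reagents that add atoms: 2,2-dimethoxypropane, COC(C)(C)OC
Why: the same transketalisation as in step 1 masks the 3,19-diol, so that both coupling partners carry identical protection; no stereocentre is touched.

**Step 4**
Reactants: 3 andrographolide 3,19-acetonide 14-acetate; 5 14-deoxy-11,12-didehydroandrographolide 3,19-acetonide (1.5 equiv)
Product: 6 C15–C12′ bis-butenolide bis-acetonide (12′S, epimer mixture at C15)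
Conditions: Cs2CO3 (1.5 equiv), MeCN, −20 to 0 °C
Reagents that add atoms: none
Why: direct vinylogous Michael addition–E1cB elimination (SN2′-type allylic substitution): the cesium 2-oxidofuran of 5 attacks through its unsubstituted γ-carbon C15 (the α-carbon is blocked by the alkenyl group) at C12′ of the (E)-alkylidene lactone on the face anti to the 14′S-acetate, the lactone enolate expels acetate to give the endocyclic butenolide, and this 1,3-transfer of chirality from C14′ fixes C12′ as S; the C15 epimers converge in step 5, and any 3 that only loses acetic acid becomes 5 itself.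

**Step 5**
Reactants: 6 C15–C12′ bis-butenolide bis-acetonide
Product: 9 target keto ester CNP0330094.1, via enol lactone 7 (not isolated), via keto ester bis-acetonide 8 (not isolated)
Conditions: Et3N (3 equiv), DMAP (20 mol %), MeOH/THF 1:1, 40 °C; then evaporate, AcOH/H2O 7:3, rt
Reagents that add atoms: methanol, CO
Why: Proposed new method: tandem vinylogous prototropic transposition and enol-lactone methanolysis; Et3N reversibly removes the doubly activated C15–H of the 3-alkenylbutenolide (giving an aromatic 2-oxidofuran), reprotonation at the remote C11 gives the conjugated (E)-3-alkylidene-2(3H)-furanone 7 in fast equilibrium with 6, and only this enol ester is opened irreversibly by methanol under DMAP acyl-transfer catalysis (new C16–OMe bond, C15 released as the ketone, E geometry thermodynamic and the same as in andrographolide), which drains the equilibrium under Curtin–Hammett control while the weak amine base is expected to leave the hindered C12′–H (set in step 4) and the second butenolide untouched; aqueous acetic acid then hydrolyses both acetonides; the closest known reaction types are the amine-mediated interconversion of 2(5H)- and 2(3H)-furanones and the alcoholysis of 3-arylidene-2(3H)-furanones or α-angelica lactone to γ-keto esters.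

**Compound list**
1 | andrographolide | C=C1CC[C@@H]2[C@](C)(CO)[C@H](O)CC[C@@]2(C)[C@@H]1C/C=C1/C(=O)OC[C@H]1O | starting material
2 | andrographolide 3,19-acetonide (3,19-O-isopropylidene) | C=C1CC[C@@H]2[C@]3(C)COC(C)(C)O[C@@H]3CC[C@@]2(C)[C@@H]1C/C=C1/C(=O)OC[C@H]1O | intermediate
3 | andrographolide 3,19-acetonide 14-acetate | C=C1CC[C@@H]2[C@]3(C)COC(C)(C)O[C@@H]3CC[C@@]2(C)[C@@H]1C/C=C1/C(=O)OC[C@H]1OC(C)=O | intermediate
4 | 14-deoxy-11,12-didehydroandrographolide (11E-dienyl butenolide) | C=C1CC[C@@H]2[C@](C)(CO)[C@H](O)CC[C@@]2(C)[C@@H]1/C=C/C1=CCOC1=O | starting material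
5 | 14-deoxy-11,12-didehydroandrographolide 3,19-acetonide | C=C1CC[C@@H]2[C@]3(C)COC(C)(C)O[C@@H]3CC[C@@]2(C)[C@@H]1/C=C/C1=CCOC1=O | intermediate
6 | bis-butenolide bis-acetonide: C15 of the dienyl butenolide bonded to C12′ (S) of a 14′-deoxy butenolide; C15 both epimers | C=C1CC[C@@H]2[C@]3(C)COC(C)(C)O[C@@H]3CC[C@@]2(C)[C@@H]1/C=C/C1=CC(OC1=O)[C@@H](C[C@@H]1C(=C)CC[C@@H]2[C@]3(C)COC(C)(C)O[C@@H]3CC[C@]21C)C1=CCOC1=O | intermediate
7 | enol lactone: (12E)-3-alkylidene-2(3H)-furanone isomer of 6 (C11H2, C12=C13, C14=C15), 12′S | C=C1CC[C@@H]2[C@]3(C)COC(C)(C)O[C@@H]3CC[C@@]2(C)[C@@H]1C/C=C1/C(=O)OC(=C1)[C@@H](C[C@@H]1C(=C)CC[C@@H]2[C@]3(C)COC(C)(C)O[C@@H]3CC[C@]21C)C1=CCOC1=O | intermediate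
8 | keto ester bis-acetonide (target with both 3,19-diols as acetonides) | C=C1CC[C@@H]2[C@]3(C)COC(C)(C)O[C@@H]3CC[C@@]2(C)[C@@H]1C/C=C(\CC(=O)[C@@H](C[C@@H]1C(=C)CC[C@@H]2[C@]3(C)COC(C)(C)O[C@@H]3CC[C@]21C)C1=CCOC1=O)C(=O)OC | intermediate
9 | target CNP0330094.1 | C=C1CC[C@@H]2[C@](C)(CO)[C@H](O)CC[C@@]2(C)[C@@H]1C/C=C(\CC(=O)[C@@H](C[C@@H]1C(=C)CC[C@@H]2[C@](C)(CO)[C@H](O)CC[C@]21C)C1=CCOC1=O)C(=O)OC | target

**Totals**
Total steps: 5. Longest linear sequence: 4 (steps 1, 2, 4, 5).

**Three steps most likely to fail**

Step 5 (the new reaction). The transposition may be slow or the equilibrium may lie on the side of 6. Some ring opening may go through the α-protonated, deconjugated enol lactone and give the 11,12-ene ester. Prolonged base could epimerise the new α-keto centre C12′ or move the alkene to C13=C14. The fallback uses only known reaction types, sets out from 3 and comes back at 7: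
- SN2′ amination of 3 with dimethylamine (THF, rt) gives 12-(dimethylamino)-14-deoxyandrographolide 3,19-acetonide F1.
- Its lithium 2-oxidofuran (LiN(SiMe3)2, THF, −78 °C; the amine is too poor a leaving group to be lost) adds to a second equivalent of 3 as in step 4. This gives the 12-dimethylamino bis-butenolide F2, in which C11 is already a CH2 group.
- Iodomethane in MeCN quaternises the amine to the trimethylammonium iodide F3.
- K2CO3 in CH2Cl2/MeCN then triggers a Mannich-methiodide-type (vinylogous Hofmann, E1cB) loss of trimethylamine across C15–H and C12–N. This can only give the 12,13-alkylidene enol lactone 7, with no methanol and no ketone present.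
- Isolated 7 is opened with MeOH and DMAP (cat.) at 0 °C to 8 and deprotected with AcOH/H2O to 9, so the α-keto centre C12′ never meets a base.

Step 4. The β-substituted acceptor is hindered, and Cs2CO3 may mainly eliminate 3, or the face selectivity at C12′ may be modest (the epimers would then be separated at the stage of 6). Any 7 formed here by base is simply carried into step 5. The fallback sets out from 5 and comes back at 6. TBSOTf and Et3N (CH2Cl2, 0 °C) convert 5 into the 2-(tert-butyldimethylsilyloxy)-3-alkenylfuran F4. This neutral silyl dienolate is coupled with 3 under Lewis-base initiation (tetrabutylammonium difluorotriphenylsilicate, 5 mol %, THF, −78 to −20 °C). It is a vinylogous Mukaiyama–Michael addition–elimination in which the expelled acetate desilylates the next molecule of F4, so no free Brønsted base that could eliminate 3 is present.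

Step 2. Acylation of the allylic 14-OH can be accompanied by base-induced loss of the new acetate to the diene, and the acetate may be labile on silica. The fallback sets out from 2 and comes back at 6. Boc2O with DMAP (cat.) in CH2Cl2 at 0 °C, without a stoichiometric amine, gives the 14-O-tert-butoxycarbonyl carbonate F5. F5 is coupled with 5 using only 10 mol % Cs2CO3. The expelled tert-butyl carbonate loses CO2, and the resulting tert-butoxide deprotonates the next molecule of 5, the way Morita–Baylis–Hillman carbonates are used.

**Further compounds**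
F1 | step 5 | 12-(dimethylamino)-14-deoxyandrographolide 3,19-acetonide (12S) | C=C1CC[C@@H]2[C@]3(C)COC(C)(C)O[C@@H]3CC[C@@]2(C)[C@@H]1C[C@H](N(C)C)C1=CCOC1=O
F2 | step 5 | 12-dimethylamino bis-butenolide (C15–C12′ linked, 12′S, bis-acetonide) | C=C1CC[C@@H]2[C@]3(C)COC(C)(C)O[C@@H]3CC[C@@]2(C)[C@@H]1C[C@H](N(C)C)C1=CC(OC1=O)[C@@H](C[C@@H]1C(=C)CC[C@@H]2[C@]3(C)COC(C)(C)O[C@@H]3CC[C@]21C)C1=CCOC1=O
F3 | step 5 | trimethylammonium iodide of F2 | C=C1CC[C@@H]2[C@]3(C)COC(C)(C)O[C@@H]3CC[C@@]2(C)[C@@H]1C[C@H]([N+](C)(C)C)C1=CC(OC1=O)[C@@H](C[C@@H]1C(=C)CC[C@@H]2[C@]3(C)COC(C)(C)O[C@@H]3CC[C@]21C)C1=CCOC1=O.[I-]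
F4 | step 4 | 2-(tert-butyldimethylsilyloxy)-3-alkenylfuran from 5 | C=C1CC[C@@H]2[C@]3(C)COC(C)(C)O[C@@H]3CC[C@@]2(C)[C@@H]1/C=C/c1ccoc1O[Si](C)(C)C(C)(C)C
F5 | step 2 | 14-O-tert-butoxycarbonyl carbonate of 2 | C=C1CC[C@@H]2[C@]3(C)COC(C)(C)O[C@@H]3CC[C@@]2(C)[C@@H]1C/C=C1/C(=O)OC[C@H]1OC(=O)OC(C)(C)C
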